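**Plan**
The retrosynthesis cuts the C11–C12 bond in the middle of the tricosanoyl chain first (C1 = ester carbonyl). It then cuts the acyl C–O bond to the 2-phenylethyl group.
Enabling feature: C11 and C12 are both unbranched CH2 groups in a bare polymethylene chain. Nine CH2 groups separate C11 from C1, and eleven carbons separate C12 from the chain end. Each is therefore the site of a primary alkyl radical that resists further oxidation and is latent in a carboxylic acid one carbon longer. The ester group and the only ring (phenyl) lie far from both reacting ends.
Forward: dodecanedioic acid 1 is mono-esterified with 2-phenylethanol 2 to give half ester 3. Anodic double decarboxylation of 3 with tridecanoic acid 4 (mixed Kolbe electrolysis, radicals 5 and 6) then joins C11 + C12 to give target 7 in the last step. CO2 is the traceless activating group on both partners.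
No ring is formed. The target has no stereocentre and no stereogenic double bond, so no stereochemistry has to be set.

Key step: step 2

Remark: the target is achiral, so "single enantiomer" is taken to mean the compound exactly as drawn.

**Step 1**
Reactants: 1 dodecanedioic acid; 2 2-phenylethanol
Product: 3 12-oxo-12-(2-phenylethoxy)dodecanoic acid (mono-2-phenylethyl dodecanedioate)
Conditions: 1 (3 equiv), p-TsOH·H2O (5 mol %), toluene, reflux, Dean–Stark; cool, filter off excess 1; SiO2
Reagents that add atoms: none
Why: Fischer esterification with azeotropic water removal, in which the threefold excess of the symmetrical diacid biases the statistical distribution towards the half ester, and the unreacted diacid, barely soluble in cold toluene, can be filtered off and reused.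

**Step 2**
Reactants: 3 12-oxo-12-(2-phenylethoxy)dodecanoic acid; 4 tridecanoic acid
Product: 7 2-phenylethyl tricosanoate, via dodecyl radical 5 (not isolated), via 11-oxo-11-(2-phenylethoxy)undecyl radical 6 (not isolated)
Conditions: 4 (4 equiv), KOH (5 mol % per CO2H), MeOH/petroleum ether, 45 °C, Pt(+)/Pt(−), undivided cell, ca. 0.25 A cm⁻², periodic polarity reversal, to pH ≈ 7; AcOH quench; SiO2
Reagents that add atoms: none
Why: This is a mixed (crossed) Kolbe electrolysis, the classical way to lengthen a fatty acid with an alkanedioic half ester: the two carboxylates adsorbed on the platinum anode each lose one electron and then CO2, the primary radicals 5 and 6 arise in high local concentration and combine at the electrode to form the C11–C12 bond, and protons are reduced to hydrogen at the cathode. No ring is closed and no stereocentre is created, so neither a mode of closure nor a controlling element is needed. The radical path is secured over the two-electron (Hofer–Moest) path by the substrate itself, since both radical carbons are unbranched primary CH2 groups without an α-heteroatom or α-aryl donor, and by smooth Pt, high current density and a weakly acidic, only partly neutralised medium. Cross- versus homo-coupling is purely statistical, so 4 is used in fourfold excess to channel most of 6 into 7, and the three possible coupling products carry zero, one and two ester groups, which should make separation on silica simple. The benzylic CH2 and the phenyl ring lie fourteen or more bonds from the carboxylate carbon and are kept off the anode by the carboxylate layer, as with the benzyl-type esters and carbamates known to survive Kolbe conditions. The phenylethyl ester should not exchange with methanol while free acid buffers the methoxide made at the cathode, which is why the current is cut at about pH 7 and the mixture is acidified at once.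

**Compound list**
1 | dodecanedioic acid | OC(=O)CCCCCCCCCCC(=O)O | starting material
2 | 2-phenylethanol | OCCc1ccccc1 | starting material
3 | 12-oxo-12-(2-phenylethoxy)dodecanoic acid | OC(=O)CCCCCCCCCCC(=O)OCCc1ccccc1 | intermediate
4 | tridecanoic acid | CCCCCCCCCCCCC(=O)O | starting material
5 | dodecyl radical | CCCCCCCCCCC[CH2] | intermediate
6 | 11-oxo-11-(2-phenylethoxy)undecyl radical | [CH2]CCCCCCCCCC(=O)OCCc1ccccc1 | intermediate
7 | 2-phenylethyl tricosanoate | CCCCCCCCCCCCCCCCCCCCCCC(=O)OCCc1ccccc1 | target

Total step count: 2
Longest linear sequence: 2 (1 → 3 → 7)

**Steps most likely to fail** (the route has only two steps, so both are ranked and there is no third entry)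

1. Step 2. Several processes may go wrong:
   - homocoupling may take too large a share of radical 6;
   - waxy deposits may passivate the anode;
   - the radicals may be over-oxidised to cations;
   - the anode may attack the phenyl ring or the benzylic position;
   - the ester may exchange with methanol if the medium turns basic.

   The fallback replaces the electrolysis by a polar, copper-catalysed sp3–sp3 cross-coupling at the same bond. It sets out from 2, which is esterified with commercial 11-bromoundecanoic acid F1 (p-TsOH, toluene, Dean–Stark) to give 2-phenylethyl 11-bromoundecanoate F2. Commercial dodecylmagnesium bromide F3 is then added slowly to F2 (Li2CuCl4 3 mol %, NMP 4 equiv, THF, 0 °C; Kochi-type coupling). Under these conditions displacement of the primary bromide should outrun addition to the ester. The fallback comes back to the route at 7.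

2. Step 1. Statistical control may be lost through a second esterification of the half ester, and separating half ester, diacid and diester may be laborious. The fallback differentiates the two carboxyl groups with a protecting group instead of statistics. It sets out from 2, which is coupled with commercial 12-(tert-butoxy)-12-oxododecanoic acid F4 (DCC, DMAP cat., CH2Cl2, 0 °C to rt; Steglich esterification) to give 1-tert-butyl 12-(2-phenylethyl) dodecanedioate F5. Acidolysis of the tert-butyl ester (TFA/CH2Cl2, rt) leaves the primary phenylethyl ester untouched. The fallback comes back to the route at 3.

**Further compounds**
F1 | step 2 | 11-bromoundecanoic acid | OC(=O)CCCCCCCCCCBr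
F2 | step 2 | 2-phenylethyl 11-bromoundecanoate | BrCCCCCCCCCCC(=O)OCCc1ccccc1
F3 | step 2 | dodecylmagnesium bromide | CCCCCCCCCCCC[Mg]Br
F4 | step 1 | 12-(tert-butoxy)-12-oxododecanoic acid | CC(C)(C)OC(=O)CCCCCCCCCCC(=O)O
F5 | step 1 | 1-tert-butyl 12-(2-phenylethyl) dodecanedioate | CC(C)(C)OC(=O)CCCCCCCCCCC(=O)OCCc1ccccc1
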